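The earlier runs and the new flask are simulated on assumed constants; noise was put on by code.

The vessel is closed and stirred, at constant temperature and volume. X and J go in as a racemate, and the flasks differ in [L].

all flasks: X 0.10 M; J 0.10 M
- noon: L 0.090 M; run made earlier
- dawn: L 1.6 M; run made earlier
- ochre: L 0.300 M; time 5.0 d
- blue: L 0.0800 M; time 5.0 d
- violet: L 1.00 M; time 5.0 d
- amber: L 1.20 M; time 5.0 d

| run | time / d | Z / % |
|---|---|---|
| noon | 0.625 | 1.3 |
| noon | 1.67 | 3.3 |
| noon | 3.00 | 4.8 |
| noon | 5.00 | 8.1 |
| dawn | 1.25 | 30.5 |
| dawn | 2.50 | 43.4 |
| dawn | 4.00 | 50.3 |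
| dawn | 5.00 | 51.5 |

(each reading ± 0.5 percentage points)

- the flasks put in order of amount of Z, in percent of the X and J together charged, best first, at 5.0 d (ochre / blue / violet / amber)
- the amount of Z, in percent of the X and J together charged of the flask you put first, at 5.0 d
- the amount of Z, in percent of the X and J together charged of the flask you put last, at 5.0 d

- L is single-handed; X and J are mirror images of each other, charged as a racemate, each of them at the stated concentration
- the earlier runs were read with a standard deviation of 0.5 percentage points
- steps thought possible: L -> G; L <-> E; X <-> J; L + X -> Z; L + J -> Q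
- the handed part of L does not stay in what it makes, so the products of the two hands are mirror images too

1. With little L, I expect Z to grow in step with [L]; noon reads 8.1 % at 5.00 d.

2. With much L, and if X and J did not turn into each other, [X] would decay in a pseudo-first-order way and Z would head for a ceiling. X is half of the charge, and J gives Q, not Z.

3. One curve joins both extremes: Z is the ceiling times one minus e^(−reach × [L]). The reach, minus ln of the unused part of X per molar of L charged, reads 1.96 M⁻¹ in noon. It is a reading, with noon's scatter, and it holds for 5.0 d.

4. For dawn the curve gives 47.8 %, but dawn reads 51.5 %. That is above the ceiling, so some J has turned into X. The small correction is this gap, 3.7 percentage points.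

5. I order the flasks by [L]. For blue I take the curve, 7.27 %. For amber I take the curve, 45.3 %, plus dawn's gap, which makes 48.9 %.

6. The forecast gives amber > violet > ochre > blue, with 47.5 % on top and 7.3 % last, and holds that “the reaction is first order in L”. Its top is lower than mine.

7. The flasks give amber > violet > ochre > blue, with 49.3 % and 7.58 %. The order stands, and both forecast numbers are within the margin.

    L → G (k = 1.78 × 10⁻⁸ s⁻¹)
    L ⇌ E (K = 0.350, k = 1.30 × 10⁻⁵ s⁻¹)
    X ⇌ J (k = 1.04 × 10⁻⁶ s⁻¹)
    L + X → Z (k = 7.40 × 10⁻⁶ M⁻¹ s⁻¹)
    L + J → Q (k = 3.00 × 10⁻⁶ M⁻¹ s⁻¹)

In blue, L and E relax towards each other with a half-life of 0.160 d, both ways together, while the step L + X → Z alone has a half-life of L of 11 d at 0.107 d. At 5.0 d blue keeps 54 % of its L and amber 64 %. The reach, read in noon, carries noon's own loss of L inside it. On blue it gave 7.27 % against 7.58 %, and on a neighbour of blue charged with 0.20 M of L it gives 16.2 % against 17.1 %.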